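Cuts: the two CH2–aryl bonds from the bridge carbons to C3 and C5 of the central ring, then each side-ring C–CH2N bond, the hindered O–CH3 bond and the three aryl–acyl bonds.
Enabling feature: the central ring has just two ring C–H carbons (C3, C5), each between two OH groups, and each bridge CH2 sits on the one side-ring carbon flanked by two OH groups.
Both side rings are identical and otherwise fully substituted (butanoyl, OMe, Me), so one ortho-quinone methide serves both bridges and cannot itself act as a carbon nucleophile.
Forward: no ring is formed. The side ring comes from 2-methylphloroglucinol in five steps and the central ring from phloroglucinol and the chiral acid in two; the three rings are then joined in one pot, at C3 and then at C5.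
Stereochemistry: the single (S) centre alpha to the central ketone is bought as (S)-2-methylbutanoic acid and only carried along; no stereocentre is created.

Key step: step 8

Assumption: ring locants count the acyl-bearing carbon as C1 and follow the name of the compound under discussion. The purchased (S)-acid is taken to be of high enantiomeric purity, which sets the ceiling for the target.

Step 1
Reactants: 1 2-methylphloroglucinol (2-methylbenzene-1,3,5-triol); 2 butanoyl chloride
Product: 3 1-(2,4,6-trihydroxy-3-methylphenyl)butan-1-one
Conditions: AlCl3 (4 equiv), CH2Cl2/MeNO2, 0 °C to 40 °C; ice/1 M HCl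
Reagents that add atoms: none
Why: Friedel–Crafts C-acylation, in which the two open ring carbons of 1 are related by symmetry so that only one monoketone can arise, and the chelated, deactivated product should resist a second acylation.

Step 2
Reactants: 3 1-(2,4,6-trihydroxy-3-methylphenyl)butan-1-one
Product: 4 1-[2-hydroxy-4,6-bis(methoxymethoxy)-3-methylphenyl]butan-1-one
Conditions: MOMCl (2.1 equiv), i-Pr2NEt (2.5 equiv), CH2Cl2, 0 °C to rt; chromatography
Reagents that add atoms: chloromethyl methyl ether, COCCl
Why: Williamson-type O-alkylation (MOM ether formation) should take the unchelated C4-OH and the C6-OH next to the ring hydrogen, whereas the C2-OH is wedged between acyl and methyl, is turned by the methyl group toward the carbonyl, holds the stronger hydrogen bond and should stay free.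

Step 3
Reactants: 4 1-[2-hydroxy-4,6-bis(methoxymethoxy)-3-methylphenyl]butan-1-one
Product: 5 1-[2-methoxy-4,6-bis(methoxymethoxy)-3-methylphenyl]butan-1-one
Conditions: MeI (3 equiv), K2CO3 (2 equiv), DMF, 40 °C
Reagents that add atoms: iodomethane, CI
Why: Williamson O-methylation of the only remaining phenol, where the polar aprotic medium breaks the chelate, carbonate is too weak to enolise the ketone for C-methylation, and MOM ethers are base-stable.

Step 4
Reactants: 5 1-[2-methoxy-4,6-bis(methoxymethoxy)-3-methylphenyl]butan-1-one
Product: 6 1-(4,6-dihydroxy-2-methoxy-3-methylphenyl)butan-1-one (side ring monomer)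
Conditions: HCl (3 M in MeOH), MeOH, 45 °C
Reagents that add atoms: none
Why: Acid-catalysed acetal exchange removes both MOM groups, and methanol captures the CH2 unit as its dimethyl acetal, so no free formaldehyde should remain to bridge the newly nucleophilic ring, while the aryl methyl ether and the ketone are inert.

Step 5
Reactants: 6 1-(4,6-dihydroxy-2-methoxy-3-methylphenyl)butan-1-one; 7 Eschenmoser salt (dimethylmethyleneiminium iodide, 1.1 equiv)
Product: 8 1-[3-(dimethylaminomethyl)-2,4-dihydroxy-6-methoxy-5-methylphenyl]butan-1-one (side ring Mannich base)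
Conditions: Et3N (1.1 equiv), CH2Cl2, 0 °C to rt; water wash, no chromatography
Reagents that add atoms: none
Why: Mannich aminomethylation with a preformed iminium ion can only strike C5 of 6, the sole ring C–H and doubly activated by its two ortho hydroxyls, and the absence of free formaldehyde together with a slight excess of 7 should prevent symmetrical methylene-bis coupling of 6.

Step 6
Reactants: 9 (S)-2-methylbutanoic acid
Product: 10 (S)-2-methylbutanoyl chloride
Conditions: (COCl)2 (1.1 equiv), DMF (cat.), CH2Cl2, 0 °C to rt; concentrated cold, used crude
Reagents that add atoms: oxalyl chloride, O=C(Cl)C(=O)Cl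
Why: Acid chloride formation through the Vilsmeier-type chloroiminium species runs cold and without base, so no ketene pathway is open and the alpha stereocentre should be retained.

Step 7
Reactants: 10 (S)-2-methylbutanoyl chloride; 11 phloroglucinol
Product: 12 (S)-2-methyl-1-(2,4,6-trihydroxyphenyl)butan-1-one (central ring)
Conditions: AlCl3 (4 equiv), CH2Cl2/MeNO2, 0 °C to rt; ice/1 M HCl; ee checked by chiral HPLC
Reagents that add atoms: none
Why: Friedel–Crafts C-acylation of the threefold-symmetric triol gives a single monoketone that is deactivated toward further acylation, and the low temperature and short contact time should limit Lewis-acid-promoted enolisation at the alpha carbon.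

Step 8
Reactants: 12 (S)-2-methyl-1-(2,4,6-trihydroxyphenyl)butan-1-one; 8 side ring Mannich base (2.3 equiv)
Product: 15 Agrimol B, via ortho-quinone methide 13 (not isolated), via mono-bridged dimer 14 (not isolated)
Conditions: 8 added in portions, degassed 1,4-dioxane, 100 °C, slow Ar sweep
Reagents that add atoms: none
Why: Heat drives a 1,4-elimination of dimethylamine from the hydrogen-bonded ortho-hydroxybenzylamine 8 to give the ortho-quinone methide 13, whose exocyclic CH2 is attacked by C3 of 12 in a conjugate addition; tautomerisation restores both arenes in 14, and the same sequence at C5 delivers 15. The closest known reaction type is the methylene bridging of acylphloroglucinols by trapping a Mannich-base-derived ortho-quinone methide with a phloroglucinol carbon nucleophile, established for dimers and trimers of this family and used here twice on one bis-nucleophile. No ring closes and no stereocentre is made; the only new bonds are CH2–C3 and CH2–C5 of the central ring. Cross- over homo-coupling rests on substitution, since every ring carbon of 8 and 13 is occupied and the side ring can therefore only be the electrophile, while 12 offers exactly two C–H sites, each between two hydroxyls. C- over O-alkylation rests on reversibility, because aryl ether adducts can revert to 13 whereas C-adducts are locked by rearomatisation, and portionwise addition keeps 13 dilute so that its self-dimerisation should stay slow. The alpha stereocentre meets only a weak amine that is swept out by the gas stream, and its ketone is held in a chelate with an ortho hydroxyl, so enolisation should remain negligible.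

Compound list
1 | 2-methylphloroglucinol (2-methylbenzene-1,3,5-triol) | Cc1c(O)cc(O)cc1O | starting material
2 | butanoyl chloride | CCCC(=O)Cl | starting material
3 | 1-(2,4,6-trihydroxy-3-methylphenyl)butan-1-one | CCCC(=O)c1c(O)c(C)c(O)cc1O | intermediate
4 | 1-[2-hydroxy-4,6-bis(methoxymethoxy)-3-methylphenyl]butan-1-one | CCCC(=O)c1c(O)c(C)c(OCOC)cc1OCOC | intermediate
5 | 1-[2-methoxy-4,6-bis(methoxymethoxy)-3-methylphenyl]butan-1-one | CCCC(=O)c1c(OC)c(C)c(OCOC)cc1OCOC | intermediate
6 | 1-(4,6-dihydroxy-2-methoxy-3-methylphenyl)butan-1-one | CCCC(=O)c1c(OC)c(C)c(O)cc1O | intermediate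
7 | Eschenmoser salt (dimethylmethyleneiminium iodide) | C=[N+](C)C.[I-] | starting material
8 | 1-[3-(dimethylaminomethyl)-2,4-dihydroxy-6-methoxy-5-methylphenyl]butan-1-one | CCCC(=O)c1c(OC)c(C)c(O)c(CN(C)C)c1O | intermediate
9 | (S)-2-methylbutanoic acid | OC(=O)[C@@H](C)CC | starting material
10 | (S)-2-methylbutanoyl chloride | ClC(=O)[C@@H](C)CC | intermediate
11 | phloroglucinol (benzene-1,3,5-triol) | Oc1cc(O)cc(O)c1 | starting material
12 | (S)-2-methyl-1-(2,4,6-trihydroxyphenyl)butan-1-one | O=C([C@@H](C)CC)c1c(O)cc(O)cc1O | intermediate
13 | 4-butanoyl-5-hydroxy-3-methoxy-2-methyl-6-methylidenecyclohexa-2,4-dien-1-one (ortho-quinone methide, formed in situ) | CCCC(=O)C1=C(O)C(=C)C(=O)C(C)=C1OC | intermediate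
14 | (S)-1-{3-[(3-butanoyl-2,6-dihydroxy-4-methoxy-5-methylphenyl)methyl]-2,4,6-trihydroxyphenyl}-2-methylbutan-1-one (mono-bridged dimer, formed in situ) | CCCC(=O)c1c(O)c(Cc2c(O)cc(O)c(C(=O)[C@@H](C)CC)c2O)c(O)c(C)c1OC | intermediate
15 | Agrimol B, (S)-1-{3,5-bis[(3-butanoyl-2,6-dihydroxy-4-methoxy-5-methylphenyl)methyl]-2,4,6-trihydroxyphenyl}-2-methylbutan-1-one | CCCC(=O)c1c(O)c(Cc2c(O)c(Cc3c(O)c(C)c(OC)c(C(=O)CCC)c3O)c(O)c(C(=O)[C@@H](C)CC)c2O)c(O)c(C)c1OC | target

Total step count: 8.
Longest linear sequence: 6 (steps 1 to 5, then step 8). The central-ring arm contributes steps 6 and 7.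

Steps most likely to fail

Step 8.
- Risks: the quinone methide may be used up by self-dimerisation or by ipso attack on unreacted Mannich base with loss of its aminomethyl group. The second bridging may lag behind the first. The liberated amine may reopen bridges already made by retro-conjugate addition, so that the rings scramble.
- Fallback (inverted polarity, so the final bonds form at the side-ring carbon instead): the route sets out from 12 and 7. Double aminomethylation (7, 2.2 equiv, Et3N, CH2Cl2) should give (S)-1-[3,5-bis(dimethylaminomethyl)-2,4,6-trihydroxyphenyl]-2-methylbutan-1-one F1.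
- F1 is then heated in degassed dioxane with an excess of the side ring monomer 6. Compound 6 has a single nucleophilic C–H, can react only once and is recoverable. The route is rejoined at 15.

Step 2.
- Risks: discrimination between the two chelated hydroxyls may be poor, with alkylation at C2-OH in place of C6-OH, and alkylation may run on to the tris-ether.
- Fallback: the O-methyl position is fixed on a ring whose two ortho hydroxyls are still equivalent, and the C-methyl group is brought in afterwards. The route sets out from 11 and 2.
- Friedel–Crafts acylation (AlCl3) gives 1-(2,4,6-trihydroxyphenyl)butan-1-one F2. Its bis-methoxymethylation (MOMCl, i-Pr2NEt) can give only one bis-ether, 1-[2-hydroxy-4,6-bis(methoxymethoxy)phenyl]butan-1-one F3.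
- Iodination ortho to the free phenol (NIS, DMF, 0 °C) gives 1-[2-hydroxy-3-iodo-4,6-bis(methoxymethoxy)phenyl]butan-1-one F4. O-methylation (MeI, K2CO3, DMF) gives 1-[3-iodo-2-methoxy-4,6-bis(methoxymethoxy)phenyl]butan-1-one F5.
- Suzuki–Miyaura methylation (MeB(OH)2, Pd(dppf)Cl2, K2CO3, dioxane/H2O) rejoins the route at 5.

Step 7.
- Risks: enantiomeric purity may erode through Lewis-acid-promoted enolisation of the acylating species or of the aluminium-bound ketone, and some diacylation may occur.
- Fallback: the electrophilic acylation is replaced by an aryl-metal acylation. The route sets out from 11 and 9.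
- Phloroglucinol is converted (MOMCl, NaH, DMF) into 1,3,5-tris(methoxymethoxy)benzene F6. Directed ortho-lithiation (n-BuLi, THF, 0 °C) gives 2,4,6-tris(methoxymethoxy)phenyllithium F7.
- Acid 9 is coupled (CDI, MeNHOMe·HCl, CH2Cl2) to the Weinreb amide (S)-N-methoxy-N,2-dimethylbutanamide F8.
- Addition of the aryllithium to the amide at −78 °C with an acetic acid quench gives (S)-2-methyl-1-[2,4,6-tris(methoxymethoxy)phenyl]butan-1-one F9. HCl in MeOH at rt rejoins the route at 12.

Further compounds
F1 | step 8 | (S)-1-[3,5-bis(dimethylaminomethyl)-2,4,6-trihydroxyphenyl]-2-methylbutan-1-one | O=C([C@@H](C)CC)c1c(O)c(CN(C)C)c(O)c(CN(C)C)c1O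
F2 | step 2 | 1-(2,4,6-trihydroxyphenyl)butan-1-one | CCCC(=O)c1c(O)cc(O)cc1O
F3 | step 2 | 1-[2-hydroxy-4,6-bis(methoxymethoxy)phenyl]butan-1-one | CCCC(=O)c1c(O)cc(OCOC)cc1OCOC
F4 | step 2 | 1-[2-hydroxy-3-iodo-4,6-bis(methoxymethoxy)phenyl]butan-1-one | CCCC(=O)c1c(O)c(I)c(OCOC)cc1OCOC
F5 | step 2 | 1-[3-iodo-2-methoxy-4,6-bis(methoxymethoxy)phenyl]butan-1-one | CCCC(=O)c1c(OC)c(I)c(OCOC)cc1OCOC
F6 | step 7 | 1,3,5-tris(methoxymethoxy)benzene | COCOc1cc(OCOC)cc(OCOC)c1
F7 | step 7 | 2,4,6-tris(methoxymethoxy)phenyllithium | [Li]c1c(OCOC)cc(OCOC)cc1OCOC
F8 | step 7 | (S)-N-methoxy-N,2-dimethylbutanamide | CON(C)C(=O)[C@@H](C)CC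
F9 | step 7 | (S)-2-methyl-1-[2,4,6-tris(methoxymethoxy)phenyl]butan-1-one | O=C([C@@H](C)CC)c1c(OCOC)cc(OCOC)cc1OCOC
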